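Ring A (the cyclohexenone) contains a semipinacol retron: ketone carbon C1, the adjacent quaternary spiro carbon C10 and the lactone OCH2 carbon C20 on it form a β-hydroxy ketone. The bond between C10 and C5 (the CH bearing CH2OH) is therefore made by Lewis-acid ring expansion of a cyclopentanol whose carbinol carbon carries a 2,2-disubstituted oxirane: C5 migrates from C1 to C10, closing the six-membered ring, fixing the quaternary centre with inversion and releasing the C1 ketone and the C20 hydroxyl in one operation. The precursor is a simple epoxy cyclopentanol from an Evans-derived cyclopentanone. Lactone, ring C and ring D are then annulated by Knoevenagel, Diels–Alder and palladium chemistry.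

Key step: step 10

Remark on numbering: atoms carry ent-kaurane numbers. Ring A = C1 (ketone), C2, C3, C4 (gem-dimethyl), C5 (bears C6H2OH), C10; lactone ring = C10, C20, O, C7, C8, C9; ring C = C8, C9, C11, C12, C13, C14; ring D = C8, C14, C13, C16 (bears OH and C17H3), C15 (ketone).

Step 1
Reactants: 1 3,3-dimethylpent-4-enoic acid; 2 (R)-4-benzyl-1,3-oxazolidin-2-one
Product: 4 (R)-4-benzyl-3-(3,3-dimethylpent-4-enoyl)-1,3-oxazolidin-2-one, via mixed pivalic anhydride 3 (not isolated)
Conditions: t-BuCOCl, Et3N, THF, −20 °C; then 2, LiCl, rt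
Reagents that add atoms: none
Why: N-acylation of the oxazolidinone through the mixed anhydride is the standard way to attach an Evans auxiliary and creates no stereocentre.

Step 2
Reactants: 4 N-acyl oxazolidinone
Product: 6 (R)-4-benzyl-3-[(2S)-2-(hydroxymethyl)-3,3-dimethylpent-4-enoyl]-1,3-oxazolidin-2-one, via titanium enolate 5 (not isolated)
Conditions: TiCl4, i-Pr2NEt, CH2Cl2, 0 °C; then 1,3,5-trioxane, TiCl4, 0 °C
Reagents that add atoms: 1,3,5-trioxane C1OCOCO1
Why: Evans alkylation of the chelated (Z)-titanium enolate with Lewis-acid-activated formaldehyde should occur on the face away from the benzyl group and so set C5 (S at the acyl α-carbon), the only stereocentre carried into ring A.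

Step 3
Reactants: 6 hydroxymethyl imide
Product: 7 (R)-4-benzyl-3-[(2S)-2-{[(tert-butyldiphenylsilyl)oxy]methyl}-3,3-dimethylpent-4-enoyl]-1,3-oxazolidin-2-one
Conditions: t-BuPh2SiCl, imidazole, DMF, rt
Reagents that add atoms: tert-butyl(chloro)diphenylsilane CC(C)(C)[Si](Cl)(c1ccccc1)c1ccccc1
Why: Standard silylation of the primary alcohol gives a robust silyl ether that protects the C6 oxygen to the last step.

Step 4
Reactants: 7 silyl ether imide
Product: 8 (2R)-2-{[(tert-butyldiphenylsilyl)oxy]methyl}-3,3-dimethylpent-4-en-1-ol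
Conditions: LiBH4, MeOH (1 equiv), THF, 0 °C
Reagents that add atoms: none
Why: Reductive cleavage of the Evans imide with LiBH4 should give the primary alcohol without touching the α-stereocentre and return the auxiliary.

Step 5
Reactants: 8 primary alcohol
Product: 9 (2S)-2-{[(tert-butyldiphenylsilyl)oxy]methyl}-3,3-dimethylpent-4-enal
Conditions: Dess–Martin periodinane, NaHCO3, CH2Cl2, 0 °C to rt
Reagents that add atoms: none
Why: Buffered Dess–Martin oxidation should give the aldehyde without epimerisation or β-elimination of the silyloxy group.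

Step 6
Reactants: 9 pent-4-enal
Product: 10 (2S)-2-{[(tert-butyldiphenylsilyl)oxy]methyl}-3,3-dimethylcyclopentan-1-one
Conditions: [Rh(Ph2PCH2CH2PPh2)]BF4 (5 mol %), CH2Cl2, rt
Reagents that add atoms: none
Why: Rhodium-catalysed intramolecular hydroacylation of a 4-pentenal (C–H oxidative addition, alkene insertion, reductive elimination) should close the cyclopentanone under neutral conditions, helped by the gem-dimethyl group, and leave the α-stereocentre intact.

Step 7
Reactants: 11 benzyl alcohol; 12 2,3-dibromoprop-1-ene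
Product: 14 benzyl 2-bromoprop-2-en-1-yl ether, via sodium benzyloxide 13 (not isolated)
Conditions: NaH, THF, 0 °C; then 12, rt
Reagents that add atoms: none
Why: Williamson ether synthesis, in which the alkoxide displaces the allylic bromide and leaves the vinylic bromide in place.

Step 8
Reactants: 14 benzyl 2-bromoallyl ether; 10 cyclopentanone
Product: 17 (1S,2S)-1-[3-(benzyloxy)prop-1-en-2-yl]-2-{[(tert-butyldiphenylsilyl)oxy]methyl}-3,3-dimethylcyclopentan-1-ol, via alkenyllithium 15 (not isolated), via alkenylcerium dichloride 16 (not isolated)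
Conditions: t-BuLi (2 equiv), Et2O, −78 °C; CeCl3, THF, −78 °C; then 10
Reagents that add atoms: none
Why: Bromine–lithium exchange and transmetallation to the weakly basic organocerium allow 1,2-addition without enolisation, and the nucleophile should enter trans to the C5 side chain of the 2-substituted cyclopentanone, which sets the carbinol centre C1.

Step 9
Reactants: 17 tertiary allylic alcohol
Product: 18 (1S,2S)-1-{(2S)-2-[(benzyloxy)methyl]oxiran-2-yl}-2-{[(tert-butyldiphenylsilyl)oxy]methyl}-3,3-dimethylcyclopentan-1-ol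
Conditions: VO(acac)2 (5 mol %), t-BuOOH, CH2Cl2, 0 °C to rt
Reagents that add atoms: tert-butyl hydroperoxide CC(C)(C)OO
Why: Hydroxyl-directed vanadium-catalysed epoxidation of the 1,1-disubstituted allylic alkene should prefer the transition state in which the unbranched ring methylene C2, not the branched C5, eclipses the benzyloxymethyl group on the alkene (minimal A(1,2) strain), which gives the (S)-oxirane at C10.

Step 10
Reactants: 18 epoxy cyclopentanol
Product: 19 (2S,3R)-2-[(benzyloxy)methyl]-3-{[(tert-butyldiphenylsilyl)oxy]methyl}-2-(hydroxymethyl)-4,4-dimethylcyclohexan-1-one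
Conditions: BF3·OEt2 (0.2 equiv), CH2Cl2, −78 °C
Reagents that add atoms: none
Why: Semipinacol rearrangement of a tertiary 2,3-epoxy alcohol: BF3 activates the oxirane oxygen, the C10–O bond breaks as the antiperiplanar C1–C5 bond migrates to C10, and the carbinol carbon becomes the C1 ketone. The closest known reaction type is the Lewis-acid ring expansion of 1-(oxiran-2-yl)cycloalkanols to 2-(hydroxymethyl)cycloalkanones with a quaternary α-carbon. Ring A is closed by a suprafacial 1,2-alkyl shift that enlarges the cyclopentane by one carbon, so no Baldwin-type closure is involved. C10 is set by the oxirane configuration because migration occurs with inversion there, whereas C5 migrates with retention and keeps the configuration from step 2, so the freed hydroxymethyl arm (C20) should lie cis to the C6 side chain. The step needs migration of C5 rather than C2, which the higher migratory aptitude of the secondary, more substituted carbon should secure. Because both arms on C10 are oxygenated methylene groups, the other oxirane epimer would also be usable after exchanging the roles of the two arms.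

Step 11
Reactants: 19 hydroxy ketone; 20 tert-butyl 3-oxopentanoate
Product: 22 3-oxopentanoate ester of the C20 hydroxyl of 19, via propionylketene 21 (not isolated)
Conditions: toluene, 110 °C (t-BuOH distilled off)
Reagents that add atoms: none
Why: Thermal loss of tert-butanol from the β-keto ester gives an acylketene that acylates the hindered neopentyl alcohol under neutral conditions, which avoids retro-aldol loss of formaldehyde from the β-hydroxy ketone.

Step 12
Reactants: 22 benzyl ether β-keto ester
Product: 23 primary alcohol (C9 hydroxyl free)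
Conditions: H2 (1 atm), Pd/C, EtOAc, rt
Reagents that add atoms: none
Why: Hydrogenolysis of the benzyl ether is selective here because no alkene is present and the silyl ether, ketone and β-keto ester are inert.

Step 13
Reactants: 23 primary alcohol
Product: 25 spirocyclic α-propionyl-α,β-unsaturated δ-lactone, via keto ester aldehyde 24 (not isolated)
Conditions: Dess–Martin periodinane, NaHCO3, CH2Cl2; then piperidine (10 mol %), AcOH (10 mol %), rt
Reagents that add atoms: none
Why: Dess–Martin oxidation gives the neopentyl aldehyde C9, which should undergo intramolecular Knoevenagel condensation with the β-keto ester methylene C8 to close the six-membered lactone.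

Step 14
Reactants: 25 unsaturated acyl lactone; 26 buta-1,3-diene
Product: 27 cis-fused cyclohexene lactone (5R,8S,9S,10S)
Conditions: ZnCl2 (20 mol %), CH2Cl2, 0 °C to rt, sealed tube
Reagents that add atoms: none
Why: Lewis-acid-promoted Diels–Alder reaction of the doubly activated cyclic dienophile gives the cis ring fusion by suprafacial addition, and the diene should approach C9 from the face of the flat C1 carbonyl, away from the branched C5, which sets C8 and C9.

Step 15
Reactants: 27 Diels–Alder adduct
Product: 28 bis(tert-butyldimethylsilyl enol ether) (C1=C2 and C15=C16)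
Conditions: TBSOTf, Et3N, CH2Cl2, 0 °C
Reagents that add atoms: tert-butyldimethylsilyl trifluoromethanesulfonate CC(C)(C)[Si](C)(C)OS(=O)(=O)C(F)(F)F
Why: Soft enolisation converts the two enolisable ketones into silyl enol ethers (C1 towards C2, C15 towards C16), while the lactone has no α-hydrogen.

Step 16
Reactants: 28 bis(silyl enol ether)
Product: 29 ring A enone with bicyclo[3.2.1]oct-11-en-15-one (16-methyl, C16 epimers)
Conditions: Pd(OAc)2 (2.2 equiv), MeCN, rt
Reagents that add atoms: none
Why: Two palladium-mediated oxidations of silyl enol ethers in one flask, Saegusa–Ito dehydrogenation giving the ring A enone and Kende–Toyota cycloalkenylation in which the side-chain palladium enolate should insert the ring C alkene in the 5-exo mode and lose a C11 hydrogen, form the C13–C16 bond on the face fixed by C8.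

Step 17
Reactants: 29 bicyclic ketone
Product: 31 16-hydroxy ketone, via potassium enolate 30 (not isolated)
Conditions: KN(SiMe3)2, THF, −78 °C; then the oxaziridine, −78 °C
Reagents that add atoms: 3-phenyl-2-(phenylsulfonyl)oxaziridine O=S(=O)(c1ccccc1)N1OC1c1ccccc1
Why: The C15 ketone is the only enolisable carbonyl, and Davis hydroxylation of its enolate should occur from the exo face (syn to the C14 bridge), which sets C16 with the hydroxyl exo and erases the C16 epimer mixture.

Step 18
Reactants: 31 alkene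
Product: 32 tert-butyldiphenylsilyl ether of the target
Conditions: H2 (1 atm), RhCl(PPh3)3 (10 mol %), benzene, rt
Reagents that add atoms: none
Why: Homogeneous hydrogenation with RhCl(PPh3)3 should reduce the isolated cis-disubstituted C11–C12 alkene in preference to the conjugated ring A enone, whose β-carbon is flanked by the quaternary C4.

Step 19
Reactants: 32 silyl ether
Product: 33 CNP0530135.1
Conditions: HF·pyridine, pyridine, THF, 0 °C to rt
Reagents that add atoms: none
Why: Buffered fluoride cleavage of the silyl ether should spare the lactone, the enone and the tertiary α-hydroxy ketone and give the target.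

Compound list
1 | 3,3-dimethylpent-4-enoic acid | C=CC(C)(C)CC(=O)O | starting material
2 | (R)-4-benzyl-1,3-oxazolidin-2-one | O=C1N[C@H](Cc2ccccc2)CO1 | starting material
3 | 3,3-dimethylpent-4-enoic pivalic anhydride | C=CC(C)(C)CC(=O)OC(=O)C(C)(C)C | intermediate
4 | (R)-4-benzyl-3-(3,3-dimethylpent-4-enoyl)-1,3-oxazolidin-2-one | C=CC(C)(C)CC(=O)N1[C@H](Cc2ccccc2)COC1=O | intermediate
5 | (Z)-trichlorotitanium enolate of 4 | C=CC(C)(C)/C=C(\O[Ti](Cl)(Cl)Cl)N1[C@H](Cc2ccccc2)COC1=O | intermediate
6 | (R)-4-benzyl-3-[(2S)-2-(hydroxymethyl)-3,3-dimethylpent-4-enoyl]-1,3-oxazolidin-2-one | C=CC(C)(C)[C@@H](CO)C(=O)N1[C@H](Cc2ccccc2)COC1=O | intermediate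
7 | (R)-4-benzyl-3-[(2S)-2-{[(tert-butyldiphenylsilyl)oxy]methyl}-3,3-dimethylpent-4-enoyl]-1,3-oxazolidin-2-one | C=CC(C)(C)[C@@H](CO[Si](c1ccccc1)(c2ccccc2)C(C)(C)C)C(=O)N3[C@H](Cc4ccccc4)COC3=O | intermediate
8 | (2R)-2-{[(tert-butyldiphenylsilyl)oxy]methyl}-3,3-dimethylpent-4-en-1-ol | C=CC(C)(C)[C@@H](CO[Si](c1ccccc1)(c2ccccc2)C(C)(C)C)CO | intermediate
9 | (2S)-2-{[(tert-butyldiphenylsilyl)oxy]methyl}-3,3-dimethylpent-4-enal | C=CC(C)(C)[C@@H](CO[Si](c1ccccc1)(c2ccccc2)C(C)(C)C)C=O | intermediate
10 | (2S)-2-{[(tert-butyldiphenylsilyl)oxy]methyl}-3,3-dimethylcyclopentan-1-one | O=C1CCC(C)(C)[C@H]1CO[Si](c2ccccc2)(c3ccccc3)C(C)(C)C | intermediate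
11 | benzyl alcohol | OCc1ccccc1 | starting material
12 | 2,3-dibromoprop-1-ene | C=C(Br)CBr | starting material
13 | sodium benzyloxide | [Na+].[O-]Cc1ccccc1 | intermediate
14 | benzyl 2-bromoprop-2-en-1-yl ether | C=C(Br)COCc1ccccc1 | intermediate
15 | [3-(benzyloxy)prop-1-en-2-yl]lithium | [Li]C(=C)COCc1ccccc1 | intermediate
16 | [3-(benzyloxy)prop-1-en-2-yl]cerium dichloride | Cl[Ce](Cl)C(=C)COCc1ccccc1 | intermediate
17 | (1S,2S)-1-[3-(benzyloxy)prop-1-en-2-yl]-2-{[(tert-butyldiphenylsilyl)oxy]methyl}-3,3-dimethylcyclopentan-1-ol (alkenyl group trans to the silyloxymethyl group) | C=C(COCc1ccccc1)[C@]2(O)CCC(C)(C)[C@H]2CO[Si](c3ccccc3)(c4ccccc4)C(C)(C)C | intermediate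
18 | (1S,2S)-1-{(2S)-2-[(benzyloxy)methyl]oxiran-2-yl}-2-{[(tert-butyldiphenylsilyl)oxy]methyl}-3,3-dimethylcyclopentan-1-ol | c1ccccc1COC[C@@]2(CO2)[C@]3(O)CCC(C)(C)[C@H]3CO[Si](c4ccccc4)(c5ccccc5)C(C)(C)C | intermediate
19 | (2S,3R)-2-[(benzyloxy)methyl]-3-{[(tert-butyldiphenylsilyl)oxy]methyl}-2-(hydroxymethyl)-4,4-dimethylcyclohexan-1-one (hydroxymethyl cis to silyloxymethyl) | CC1(C)CCC(=O)[C@](COCc2ccccc2)(CO)[C@@H]1CO[Si](c3ccccc3)(c4ccccc4)C(C)(C)C | intermediate
20 | tert-butyl 3-oxopentanoate | CCC(=O)CC(=O)OC(C)(C)C | starting material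
21 | propionylketene (3-oxopent-1-en-1-one) | CCC(=O)C=C=O | intermediate
22 | 3-oxopentanoate ester of the C20 hydroxyl of 19 (ring configuration unchanged) | CC1(C)CCC(=O)[C@](COCc2ccccc2)(COC(=O)CC(=O)CC)[C@@H]1CO[Si](c3ccccc3)(c4ccccc4)C(C)(C)C | intermediate
23 | debenzylated alcohol of 22 (C9 hydroxymethyl, C20 keto ester) | CC1(C)CCC(=O)[C@](CO)(COC(=O)CC(=O)CC)[C@@H]1CO[Si](c2ccccc2)(c3ccccc3)C(C)(C)C | intermediate
24 | C9 aldehyde of 23 | CC1(C)CCC(=O)[C@](C=O)(COC(=O)CC(=O)CC)[C@@H]1CO[Si](c2ccccc2)(c3ccccc3)C(C)(C)C | intermediate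
25 | spirocyclic 3-propionyl-5,6-dihydro-2H-pyran-2-one, spiro-fused at C10 to the cyclohexanone (C8=C9 alkene; 5R,10S) | CC1(C)CCC(=O)[C@]2(COC(=O)C(C(=O)CC)=C2)[C@@H]1CO[Si](c3ccccc3)(c4ccccc4)C(C)(C)C | intermediate
26 | buta-1,3-diene | C=CC=C | starting material
27 | cis-fused cyclohexene lactone, Diels–Alder adduct (5R,8S,9S,10S; C12=C13 alkene; propionyl on C8) | CC1(C)CCC(=O)[C@]2(COC(=O)[C@@]3(C(=O)CC)CC=CC[C@H]32)[C@@H]1CO[Si](c4ccccc4)(c5ccccc5)C(C)(C)C | intermediate
28 | bis(tert-butyldimethylsilyl enol ether) of 27 (C1=C2 and C15=C16; enol ether geometry not fixed) | CC1(C)CC=C(O[Si](C)(C)C(C)(C)C)[C@]2(COC(=O)[C@@]3(C(O[Si](C)(C)C(C)(C)C)=CC)CC=CC[C@H]32)[C@@H]1CO[Si](c4ccccc4)(c5ccccc5)C(C)(C)C | intermediate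
29 | ring A enone with bicyclo[3.2.1]oct-11-en-15-one (16-methyl, C16 epimers; other centres as in the target) | CC1(C)C=CC(=O)[C@]2(COC(=O)[C@@]34C[C@@H](C=C[C@H]32)C(C)C4=O)[C@@H]1CO[Si](c5ccccc5)(c6ccccc6)C(C)(C)C | intermediate
30 | potassium C15–C16 enolate of 29 | CC1(C)C=CC(=O)[C@]2(COC(=O)[C@@]34C[C@@H](C=C[C@H]32)C(C)=C4[O-])[C@@H]1CO[Si](c5ccccc5)(c6ccccc6)C(C)(C)C.[K+] | intermediate
31 | 16-hydroxy-16-methyl-15-ketone with C11=C12 alkene (hydroxyl exo; all centres as in the target) | CC1(C)C=CC(=O)[C@]2(COC(=O)[C@@]34C[C@@H](C=C[C@H]32)[C@](C)(O)C4=O)[C@@H]1CO[Si](c5ccccc5)(c6ccccc6)C(C)(C)C | intermediate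
32 | C6 tert-butyldiphenylsilyl ether of the target | CC1(C)C=CC(=O)[C@]2(COC(=O)[C@@]34C[C@@H](CC[C@H]32)[C@](C)(O)C4=O)[C@@H]1CO[Si](c5ccccc5)(c6ccccc6)C(C)(C)C | intermediate
33 | CNP0530135.1 (5R,8S,9S,10S,13R,16S) | CC1(C)C=CC(=O)[C@]2(COC(=O)[C@@]34C[C@@H](CC[C@H]32)[C@](C)(O)C4=O)[C@@H]1CO | target

Total step count: 19. Longest linear sequence: 18 steps (steps 1–6 and 8–19; step 7 is a one-step branch).

Steps most likely to fail

Step 10. The risk is migration of the C2 methylene instead of C5, which would expand the ring on the wrong side. The fallback sets out from 10 and returns at 19. The kinetic enolate of 10 (lithium diisopropylamide, THF, −78 °C) is sulfenylated with diphenyl disulfide at C2 to give the 5-(phenylsulfanyl)cyclopentanone F1. Addition of 16 as in step 8 gives the allylic alcohol F2. VO(acac)2 with excess t-BuOOH epoxidises the alkene and oxidises the sulfide to the sulfone, giving the epoxy sulfone F3. With BF3·OEt2 only C5 can then migrate, because the sulfonyl-bearing carbon is electron-poor, and the product is the 2-(phenylsulfonyl)cyclohexanone F4. Reductive desulfonylation with Al(Hg) in aqueous THF gives 19.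

Step 16. The risk is that β-hydride elimination of the side-chain palladium enolate, or endo-mode insertion, outruns the 5-exo cyclisation. The fallback sets out from 27 and returns at 31. The C12–C13 alkene is epoxidised on the face opposite the propionyl group (m-CPBA, or N-bromosuccinimide in aqueous solvent followed by K2CO3 if the other face reacts first) to give the oxirane F5. KN(SiMe3)2 forms the C15 enolate, which opens the oxirane at C13 in a 5-exo-tet alkylation and gives the C12 alcohol F6. Dehydration with Martin sulfurane gives the C11–C12 alkene F7. TBSOTf and Et3N give the bis(silyl enol ether) F8, and Pd(OAc)2 (Saegusa–Ito oxidation at both sites) gives the bis-enone F9, which carries the ring A enone and a 16-methylene-15-ketone. Mukaiyama hydration of the exocyclic enone (Mn(dpm)3, PhSiH3, O2, then P(OEt)3), in which the C16 radical is trapped from the exo face, gives 31.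

Step 9. The risk is poor facial selectivity in the directed epoxidation. The fallback sets out from 17 and returns at 24; it uses the other epimer by exchanging the roles of the two arms on C10. The epimeric oxirane F10 (formed alongside 18, or favoured with m-CPBA) is rearranged as in step 10 to the rearranged ketone F11, whose free hydroxymethyl arm is trans to the C6 side chain. Dess–Martin oxidation of that arm gives the aldehyde F12, and hydrogenolysis (H2, Pd/C) of the benzyl ether gives the hydroxy aldehyde F13. Acylation with 20 as in step 11 gives 24, which closes to 25 under the amine catalysis of step 13.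

Further compounds
F1 | step 10 | (2S)-2-{[(tert-butyldiphenylsilyl)oxy]methyl}-3,3-dimethyl-5-(phenylsulfanyl)cyclopentan-1-one (epimers at the sulfur-bearing carbon) | O=C1C(Sc2ccccc2)CC(C)(C)[C@H]1CO[Si](c3ccccc3)(c4ccccc4)C(C)(C)C
F2 | step 10 | 5-(phenylsulfanyl) analogue of allylic alcohol 17 | C=C(COCc1ccccc1)[C@]2(O)C(Sc3ccccc3)CC(C)(C)[C@H]2CO[Si](c4ccccc4)(c5ccccc5)C(C)(C)C
F3 | step 10 | 5-(phenylsulfonyl) analogue of epoxy alcohol 18 | c1ccccc1COC[C@@]2(CO2)[C@]3(O)C(S(=O)(=O)c4ccccc4)CC(C)(C)[C@H]3CO[Si](c5ccccc5)(c6ccccc6)C(C)(C)C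
F4 | step 10 | 6-(phenylsulfonyl) derivative of cyclohexanone 19 (sulfonyl on C2 of ring A) | CC1(C)CC(S(=O)(=O)c2ccccc2)C(=O)[C@](COCc3ccccc3)(CO)[C@@H]1CO[Si](c4ccccc4)(c5ccccc5)C(C)(C)C
F5 | step 16 | C12–C13 oxirane of 27, oxygen on the face opposite the propionyl group | CC1(C)CCC(=O)[C@]2(COC(=O)[C@@]3(C(=O)CC)C[C@H]4O[C@H]4C[C@H]32)[C@@H]1CO[Si](c5ccccc5)(c6ccccc6)C(C)(C)C
F6 | step 16 | bicyclo[3.2.1]octan-15-one with axial C12 hydroxyl and 16-methyl (C16 epimers), ring A saturated ketone | CC1(C)CCC(=O)[C@]2(COC(=O)[C@@]34C[C@@H]([C@@H](O)C[C@H]32)C(C)C4=O)[C@@H]1CO[Si](c5ccccc5)(c6ccccc6)C(C)(C)C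
F7 | step 16 | 2,3-dihydro analogue of 29 (C11=C12 alkene, ring A saturated ketone) | CC1(C)CCC(=O)[C@]2(COC(=O)[C@@]34C[C@@H](C=C[C@H]32)C(C)C4=O)[C@@H]1CO[Si](c5ccccc5)(c6ccccc6)C(C)(C)C
F8 | step 16 | bis(tert-butyldimethylsilyl enol ether) of F7 (C1=C2 and C15=C16) | CC1(C)CC=C(O[Si](C)(C)C(C)(C)C)[C@]2(COC(=O)[C@@]34C[C@@H](C=C[C@H]32)C(C)=C4O[Si](C)(C)C(C)(C)C)[C@@H]1CO[Si](c5ccccc5)(c6ccccc6)C(C)(C)C
F9 | step 16 | bis-enone: ring A enone and 16-methylene-15-ketone with C11=C12 alkene | CC1(C)C=CC(=O)[C@]2(COC(=O)[C@@]34C[C@@H](C=C[C@H]32)C(=C)C4=O)[C@@H]1CO[Si](c5ccccc5)(c6ccccc6)C(C)(C)C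
F10 | step 9 | (2R)-oxirane epimer of 18 | c1ccccc1COC[C@]2(CO2)[C@]3(O)CCC(C)(C)[C@H]3CO[Si](c4ccccc4)(c5ccccc5)C(C)(C)C
F11 | step 9 | C10 epimer of 19 (free hydroxymethyl trans to silyloxymethyl, benzyloxymethyl cis) | CC1(C)CCC(=O)[C@](CO)(COCc2ccccc2)[C@@H]1CO[Si](c3ccccc3)(c4ccccc4)C(C)(C)C
F12 | step 9 | C9 aldehyde of F11 | CC1(C)CCC(=O)[C@](C=O)(COCc2ccccc2)[C@@H]1CO[Si](c3ccccc3)(c4ccccc4)C(C)(C)C
F13 | step 9 | debenzylated hydroxy aldehyde (C9 formyl, C20 hydroxymethyl) | CC1(C)CCC(=O)[C@](C=O)(CO)[C@@H]1CO[Si](c2ccccc2)(c3ccccc3)C(C)(C)C
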